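## Retrosynthetic overview

1. The C50 carotenoid is cut at C15'–C14' and, in the same operation, at C14–C15 and at both C13/C13' methyl bonds. This leads back to two ring-bearing terminal trienynes (20 and 40), Me3Al and the two-carbon linchpin (E)-1-bromo-2-iodoethene (2).
2. Enabling feature: the unsubstituted central (E)-C15=C15' ethene unit sits between two methyl-bearing trisubstituted alkenes (C13=C14 and C13'=C14'), each the imprint of a syn-methylmetalation of a terminal alkyne. The two halves of the polyene differ only at C2/C2' of the two 2,6,6-trimethylcyclohexene rings.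
3. Each trienyne comes from a ring enol triflate by Heck reaction with methyl vinyl ketone, ketone-to-alkyne conversion, and methylalumination/coupling with 2/ethynylation.
4. No ring is closed in the route: both six-membered rings come from 2-methylcyclohex-2-enone (ring A of the left half first, ring B of the right half second). C2 (R) and C2' (S) are set by enantiomeric copper-catalysed conjugate additions; the side chains come from cross-metathesis (prenyl) or ozonolysis/Knoevenagel/reduction (diol).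
5. The last step removes the two silyl ethers with fluoride.

Key step: step 21

## Remarks

- Abbreviations: ring A group = (5R)-2,6,6-trimethyl-5-(3-methylbut-2-en-1-yl)cyclohex-1-en-1-yl, bonded through C1. Ring B group = (5S)-5-{4-[(tert-butyldimethylsilyl)oxy]-3-{[(tert-butyldimethylsilyl)oxy]methyl}but-2-en-1-yl}-2,6,6-trimethylcyclohex-1-en-1-yl, bonded through C1. TBS = tert-butyldimethylsilyl.
- The configuration at the ring stereocentre does not change after steps 2 and 10. Its CIP descriptor changes formally in steps 3, 4, 11 and 12, because the priority of the side chain relative to the ring CH2 changes.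
- Assumption: the antipode of the NHC ligand that gives (3R)-6 is to be identified in a pilot run; its mirror image is used in step 10.
- Compounds 9, 25 and 27 are expected as E/Z mixtures (E drawn); both isomers converge in steps 5 and 14.
- The aluminium and ammonium alkoxides of steps 16 and 22, which are only hydrolysed on work-up, are not numbered.
- All polyenes (from 13 and 33 onward) are handled under argon with exclusion of light.

## Route

**Linchpin**

Step 1
Reactants: 1 acetylene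
Product: 2 (E)-1-bromo-2-iodoethene
Conditions: IBr, 48% aq. HBr, 0 °C, acetylene stream
Reagents that add atoms: iodine monobromide, SMILES IBr
Why: Electrophilic anti addition of IBr across the triple bond (alkyne halogenation through an iodonium ion) should give the E dihaloethene.

**Left trienyne (ring A)**

Step 2
Reactants: 3 2-methylcyclohex-2-en-1-one; 4 but-3-en-1-ylmagnesium bromide
Product: 6 (3R)-3-(but-3-en-1-yl)-2,2-dimethylcyclohexan-1-one, via bromomagnesium enolate 5 (not isolated)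
Conditions: Cu(OTf)2 (3 mol %), chiral NHC ligand from a C2-symmetric 4,5-diphenylimidazolinium salt (4 mol %), Et2O, −30 °C; then MeI, DMPU, −30 → 23 °C
Reagents that add atoms: iodomethane, SMILES CI
Why: Copper-catalysed asymmetric conjugate addition of a Grignard reagent to an α-substituted cyclic enone, followed by C-methylation of the magnesium enolate, in which the chiral NHC–copper complex selects the enone face and so sets C3 while the methylation creates the non-stereogenic gem-dimethyl carbon.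

Step 3
Reactants: 6 (3R)-3-(but-3-en-1-yl)-2,2-dimethylcyclohexan-1-one
Product: 8 (3S,6RS)-3-(but-3-en-1-yl)-2,2,6-trimethylcyclohexan-1-one, via lithium enolate 7 (not isolated)
Conditions: LiN(i-Pr)2, THF, −78 °C; MeI, −78 → 0 °C
Reagents that add atoms: iodomethane, SMILES CI
Why: Enolate alkylation in which only C6 carries α-hydrogens, so the regiochemistry is fixed; the uncontrolled C6 centre becomes sp2 in step 6.

Step 4
Reactants: 8 (3S,6RS)-3-(but-3-en-1-yl)-2,2,6-trimethylcyclohexan-1-one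
Product: 9 (3R,6RS)-3-[(2E)-but-2-en-1-yl]-2,2,6-trimethylcyclohexan-1-one
Conditions: Co(salen)Cl [salen = N,N'-bis(3,5-di-tert-butylsalicylidene)cyclohexane-1,2-diaminate] (3 mol %), PhSiH3 (6 mol %), benzene, 23 °C
Reagents that add atoms: none
Why: Cobalt-hydride hydrogen-atom-transfer isomerisation should move the terminal alkene by one position only, to the 2-alkene, and leave the ketone untouched.

Step 5
Reactants: 9 (3R,6RS)-3-[(2E)-but-2-en-1-yl]-2,2,6-trimethylcyclohexan-1-one
Product: 10 (3R,6RS)-2,2,6-trimethyl-3-(3-methylbut-2-en-1-yl)cyclohexan-1-one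
Conditions: second-generation Grubbs catalyst RuCl2(=CHPh)(PCy3)(H2IMes) (5 mol %), 2-methylbut-2-ene (large excess), CH2Cl2, 40 °C
Reagents that add atoms: 2-methylbut-2-ene, SMILES CC=C(C)C
Why: Olefin cross-metathesis should exchange the ethylidene terminus of the side-chain alkene for the isopropylidene unit of 2-methylbut-2-ene and so give the prenyl group.

Step 6
Reactants: 10 (3R,6RS)-2,2,6-trimethyl-3-(3-methylbut-2-en-1-yl)cyclohexan-1-one
Product: 12 (5R)-2,6,6-trimethyl-5-(3-methylbut-2-en-1-yl)cyclohex-1-en-1-yl trifluoromethanesulfonate, via lithium enolate 11 (not isolated)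
Conditions: LiN(i-Pr)2, THF, −78 → 0 °C; PhNTf2, −78 → 23 °C
Reagents that add atoms: N-phenylbis(trifluoromethanesulfonimide), SMILES O=S(=O)(N(c1ccccc1)S(=O)(=O)C(F)(F)F)C(F)(F)F
Why: Enol triflate formation, in which deprotonation is possible only at C6 and O-sulfonylation of the enolate gives the tetrasubstituted vinyl triflate from both C6 epimers.

Step 7
Reactants: 12 (5R)-2,6,6-trimethyl-5-(3-methylbut-2-en-1-yl)cyclohex-1-en-1-yl trifluoromethanesulfonate
Product: 13 (3E)-4-(ring A)but-3-en-2-one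
Conditions: Pd(OAc)2 (5 mol %), PPh3 (10 mol %), Et3N, methyl vinyl ketone (3 equiv), DMF, 70 °C
Reagents that add atoms: but-3-en-2-one, SMILES C=CC(C)=O
Why: Mizoroki–Heck reaction, in which zerovalent palladium adds to the vinyl triflate, the enone inserts at its terminal carbon and β-hydride elimination should give the (E)-dienone.

Step 8
Reactants: 13 (3E)-4-(ring A)but-3-en-2-one
Product: 17 (1E)-1-(ring A)but-1-en-3-yne, via lithium dienolate 14 (not isolated), via enol phosphate 15 (not isolated), via lithium acetylide 16 (not isolated)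
Conditions: LiN(i-Pr)2 (1.05 equiv), THF, −78 °C; ClP(O)(OEt)2, −78 → 23 °C; LiN(i-Pr)2 (2.3 equiv), −78 → 23 °C; aq. NH4Cl
Reagents that add atoms: none
Why: Ketone-to-alkyne conversion through the enol phosphate, in which kinetic deprotonation at the acetyl methyl group, O-phosphorylation and base-induced elimination of diethyl phosphate should give the terminal enyne.

Step 9
Reactants: 17 (1E)-1-(ring A)but-1-en-3-yne; 2 (E)-1-bromo-2-iodoethene
Product: 20 (3E,5E,7E)-6-methyl-8-(ring A)octa-3,5,7-trien-1-yne, via dienylalane 18 (not isolated), via bromotriene 19 (not isolated)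
Conditions: Me3Al (2 equiv), Cp2ZrCl2 (25 mol %), ClCH2CH2Cl, 23 °C; volatiles removed in vacuo, THF; 2 (1.1 equiv), Pd(PPh3)4 (5 mol %), 0 → 23 °C; then HC≡CZnBr (from HC≡CMgBr and ZnBr2, 2 equiv), 23 °C
Reagents that add atoms: trimethylaluminium, SMILES C[Al](C)C; ethynylmagnesium bromide, SMILES C#C[Mg]Br
Why: Zirconium-catalysed syn-methylalumination puts methyl on C9 and aluminium on C10, palladium-catalysed coupling then occurs first at the C–I bond of 2, and the remaining alkenyl bromide is ethynylated by Negishi coupling, each with retention of alkene geometry.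

**Right trienyne (ring B)**

Step 10
Reactants: 3 2-methylcyclohex-2-en-1-one; 4 but-3-en-1-ylmagnesium bromide
Product: 22 (3S)-3-(but-3-en-1-yl)-2,2-dimethylcyclohexan-1-one, via bromomagnesium enolate 21 (not isolated)
Conditions: Cu(OTf)2 (3 mol %), mirror-image NHC ligand of step 2 (4 mol %), Et2O, −30 °C; then MeI, DMPU, −30 → 23 °C
Reagents that add atoms: iodomethane, SMILES CI
Why: The same copper-catalysed asymmetric conjugate addition with enolate methylation as in step 2, in which the antipodal ligand selects the opposite enone face and sets C3 as S.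

Step 11
Reactants: 22 (3S)-3-(but-3-en-1-yl)-2,2-dimethylcyclohexan-1-one
Product: 24 (3R,6RS)-3-(but-3-en-1-yl)-2,2,6-trimethylcyclohexan-1-one, via lithium enolate 23 (not isolated)
Conditions: LiN(i-Pr)2, THF, −78 °C; MeI, −78 → 0 °C
Reagents that add atoms: iodomethane, SMILES CI
Why: Enolate alkylation at C6, the only enolisable position.

Step 12
Reactants: 24 (3R,6RS)-3-(but-3-en-1-yl)-2,2,6-trimethylcyclohexan-1-one
Product: 25 (3S,6RS)-3-[(2E)-but-2-en-1-yl]-2,2,6-trimethylcyclohexan-1-one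
Conditions: Co(salen)Cl (3 mol %), PhSiH3 (6 mol %), benzene, 23 °C
Reagents that add atoms: none
Why: Cobalt-hydride hydrogen-atom-transfer isomerisation of the terminal alkene by one position, as in step 4.

Step 13
Reactants: 25 (3S,6RS)-3-[(2E)-but-2-en-1-yl]-2,2,6-trimethylcyclohexan-1-one
Product: 27 (5S)-5-[(2E)-but-2-en-1-yl]-2,6,6-trimethylcyclohex-1-en-1-yl trifluoromethanesulfonate, via lithium enolate 26 (not isolated)
Conditions: LiN(i-Pr)2, THF, −78 → 0 °C; PhNTf2, −78 → 23 °C
Reagents that add atoms: N-phenylbis(trifluoromethanesulfonimide), SMILES O=S(=O)(N(c1ccccc1)S(=O)(=O)C(F)(F)F)C(F)(F)F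
Why: Enol triflate formation at the only enolisable position, which also removes the ketone before the reductions that follow.

Step 14
Reactants: 27 (5S)-5-[(2E)-but-2-en-1-yl]-2,6,6-trimethylcyclohex-1-en-1-yl trifluoromethanesulfonate
Product: 29 (5S)-2,6,6-trimethyl-5-(2-oxoethyl)cyclohex-1-en-1-yl trifluoromethanesulfonate, via ozonide 28 (not isolated)
Conditions: O3 (1 equiv, Sudan Red 7B end point), CH2Cl2, −78 °C; PPh3, −78 → 23 °C
Reagents that add atoms: ozone, SMILES [O-][O+]=O
Why: Ozonolysis, in which the electron-rich disubstituted side-chain alkene should react far faster than the electron-poor tetrasubstituted enol triflate, and PPh3 reduces the ozonide to the aldehyde.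

Step 15
Reactants: 29 (5S)-2,6,6-trimethyl-5-(2-oxoethyl)cyclohex-1-en-1-yl trifluoromethanesulfonate
Product: 30 dimethyl 2-{2-[(1S)-2,2,4-trimethyl-3-{[(trifluoromethyl)sulfonyl]oxy}cyclohex-3-en-1-yl]ethylidene}propanedioate
Conditions: CH2(CO2Me)2 (1.2 equiv), piperidine (10 mol %), AcOH (10 mol %), 4 Å molecular sieves, CH2Cl2, 0 → 23 °C
Reagents that add atoms: dimethyl malonate, SMILES COC(=O)CC(=O)OC
Why: Knoevenagel condensation of the unhindered aldehyde with the malonate under mild amine/acid catalysis should give the alkylidene malonate.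

Step 16
Reactants: 30 dimethyl 2-{2-[(1S)-2,2,4-trimethyl-3-{[(trifluoromethyl)sulfonyl]oxy}cyclohex-3-en-1-yl]ethylidene}propanedioate
Product: 31 (5S)-5-[4-hydroxy-3-(hydroxymethyl)but-2-en-1-yl]-2,6,6-trimethylcyclohex-1-en-1-yl trifluoromethanesulfonate
Conditions: i-Bu2AlH (5 equiv), CH2Cl2, −78 → −20 °C; aq. potassium sodium tartrate
Reagents that add atoms: none
Why: 1,2-Reduction of both conjugated esters by the aluminium hydride at low temperature should give the 2-alkylidenepropane-1,3-diol, with the enol triflate inert.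

Step 17
Reactants: 31 (5S)-5-[4-hydroxy-3-(hydroxymethyl)but-2-en-1-yl]-2,6,6-trimethylcyclohex-1-en-1-yl trifluoromethanesulfonate
Product: 32 (5S)-5-{4-[(tert-butyldimethylsilyl)oxy]-3-{[(tert-butyldimethylsilyl)oxy]methyl}but-2-en-1-yl}-2,6,6-trimethylcyclohex-1-en-1-yl trifluoromethanesulfonate
Conditions: TBSCl (2.5 equiv), imidazole (5 equiv), DMF, 23 °C
Reagents that add atoms: tert-butyldimethylsilyl chloride, SMILES CC(C)(C)[Si](C)(C)Cl
Why: Silylation of both primary allylic alcohols gives ethers that tolerate the amide bases and Me3Al used later and that fluoride removes at the end.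

Step 18
Reactants: 32 (5S)-5-{4-[(tert-butyldimethylsilyl)oxy]-3-{[(tert-butyldimethylsilyl)oxy]methyl}but-2-en-1-yl}-2,6,6-trimethylcyclohex-1-en-1-yl trifluoromethanesulfonate
Product: 33 (3E)-4-(ring B)but-3-en-2-one
Conditions: Pd(OAc)2 (5 mol %), PPh3 (10 mol %), Et3N, methyl vinyl ketone (3 equiv), DMF, 70 °C
Reagents that add atoms: but-3-en-2-one, SMILES C=CC(C)=O
Why: Mizoroki–Heck reaction as in step 7; the allylic silyl ethers are poor leaving groups and should not ionise on palladium.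

Step 19
Reactants: 33 (3E)-4-(ring B)but-3-en-2-one
Product: 37 (1E)-1-(ring B)but-1-en-3-yne, via lithium dienolate 34 (not isolated), via enol phosphate 35 (not isolated), via lithium acetylide 36 (not isolated)
Conditions: LiN(i-Pr)2 (1.05 equiv), THF, −78 °C; ClP(O)(OEt)2, −78 → 23 °C; LiN(i-Pr)2 (2.3 equiv), −78 → 23 °C; aq. NH4Cl
Reagents that add atoms: none
Why: Ketone-to-alkyne conversion through the enol phosphate as in step 8.

Step 20
Reactants: 37 (1E)-1-(ring B)but-1-en-3-yne; 2 (E)-1-bromo-2-iodoethene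
Product: 40 (3E,5E,7E)-6-methyl-8-(ring B)octa-3,5,7-trien-1-yne, via dienylalane 38 (not isolated), via bromotriene 39 (not isolated)
Conditions: Me3Al (2 equiv), Cp2ZrCl2 (25 mol %), ClCH2CH2Cl, 23 °C; volatiles removed in vacuo, THF; 2 (1.1 equiv), Pd(PPh3)4 (5 mol %), 0 → 23 °C; then HC≡CZnBr (from HC≡CMgBr and ZnBr2, 2 equiv), 23 °C
Reagents that add atoms: trimethylaluminium, SMILES C[Al](C)C; ethynylmagnesium bromide, SMILES C#C[Mg]Br
Why: Zirconium-catalysed syn-methylalumination followed by iodide-selective alkenyl coupling with 2 and Negishi ethynylation of the bromide, as in step 9; the silyl ethers should tolerate Me3Al at 23 °C.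

**Assembly**

Step 21
Reactants: 20 (3E,5E,7E)-6-methyl-8-(ring A)octa-3,5,7-trien-1-yne; 2 (E)-1-bromo-2-iodoethene; 40 (3E,5E,7E)-6-methyl-8-(ring B)octa-3,5,7-trien-1-yne
Product: 44 (all-E,2R,2'S)-2'-{4-[(tert-butyldimethylsilyl)oxy]-3-{[(tert-butyldimethylsilyl)oxy]methyl}but-2-en-1-yl}-2-(3-methylbut-2-en-1-yl)-β,β-carotene, via left tetraenylalane 41 (not isolated), via left pentaenyl bromide 42 (not isolated), via right tetraenylalane 43 (not isolated)
Conditions: 20, Me3Al (2 equiv), Cp2ZrCl2 (25 mol %), ClCH2CH2Cl, 23 °C; volatiles removed in vacuo, THF; 2 (1.0 equiv), Pd2(dba)3 (2.5 mol %), P(2-furyl)3 (10 mol %), 0 → 23 °C; then 43 [from 40 (1.1 equiv), Me3Al (2 equiv), Cp2ZrCl2 (25 mol %), ClCH2CH2Cl, 23 °C; volatiles removed, THF], ZnCl2 (0.5 equiv), DMF, 23 °C; argon, dark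
Reagents that add atoms: trimethylaluminium, SMILES C[Al](C)C
Why: Each terminal trienyne undergoes zirconium-catalysed syn-methylalumination (methyl to C13 or C13', aluminium to C14 or C14'); zerovalent palladium then inserts into the weaker C–I bond of 2, alane 41 transmetalates and reductive elimination forms C14–C15 to give bromide 42, and a second oxidative addition at C–Br with zinc-assisted transmetalation of alane 43 forms the C15'–C14' bond. The closest known reaction type is the zirconium-catalysed carboalumination of conjugated enynes followed by palladium/zinc-mediated alkenyl–alkenyl (Negishi) coupling with (E)-1,2-dihaloethenes. No ring is closed and no stereocentre is created; C2 and C2' are remote and untouched, the two new trisubstituted alkenes are E because carbometalation is syn and coupling proceeds with retention, and the central E geometry is carried in from 2. The step needs regioselective carbometalation (secured by the terminal alkyne, aluminium going to the unsubstituted carbon), halogen discrimination (iodide before bromide, secured by the two different halogens of the linchpin and by adding 43 only after 41 is consumed) and hetero- over homo-assembly (secured by the one-to-one ratio of 41 and 2). Homo-assembled carotenes would carry zero or four silyloxy groups and should separate from 44 by polarity.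

Step 22
Reactants: 44 (all-E,2R,2'S)-2'-{4-[(tert-butyldimethylsilyl)oxy]-3-{[(tert-butyldimethylsilyl)oxy]methyl}but-2-en-1-yl}-2-(3-methylbut-2-en-1-yl)-β,β-carotene
Product: 45 (all-E,2R,2'S)-2'-[4-hydroxy-3-(hydroxymethyl)but-2-en-1-yl]-2-(3-methylbut-2-en-1-yl)-β,β-carotene (target)
Conditions: Bu4NF (3 equiv), THF, 0 → 23 °C, argon, dark
Reagents that add atoms: none
Why: Fluoride-mediated desilylation of the two primary allylic silyl ethers under cold, neutral, light-free conditions should leave the polyene geometry and both stereocentres untouched.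

## Compound list

1 | acetylene | C#C | starting material
2 | (E)-1-bromo-2-iodoethene | Br/C=C/I | intermediate
3 | 2-methylcyclohex-2-en-1-one | CC1=CCCCC1=O | starting material
4 | but-3-en-1-ylmagnesium bromide | C=CCC[Mg]Br | starting material
5 | bromomagnesium (3R)-3-(but-3-en-1-yl)-2-methylcyclohex-1-en-1-olate | C=CCC[C@H]1CCCC(O[Mg]Br)=C1C | intermediate
6 | (3R)-3-(but-3-en-1-yl)-2,2-dimethylcyclohexan-1-one | C=CCC[C@H]1CCCC(=O)C1(C)C | intermediate
7 | lithium (5S)-5-(but-3-en-1-yl)-6,6-dimethylcyclohex-1-en-1-olate | C=CCC[C@H]1CCC=C(O[Li])C1(C)C | intermediate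
8 | (3S,6RS)-3-(but-3-en-1-yl)-2,2,6-trimethylcyclohexan-1-one | C=CCC[C@H]1CCC(C)C(=O)C1(C)C | intermediate
9 | (3R,6RS)-3-[(2E)-but-2-en-1-yl]-2,2,6-trimethylcyclohexan-1-one | C/C=C/C[C@H]1CCC(C)C(=O)C1(C)C | intermediate
10 | (3R,6RS)-2,2,6-trimethyl-3-(3-methylbut-2-en-1-yl)cyclohexan-1-one | CC(C)=CC[C@H]1CCC(C)C(=O)C1(C)C | intermediate
11 | lithium (5R)-2,6,6-trimethyl-5-(3-methylbut-2-en-1-yl)cyclohex-1-en-1-olate | CC(C)=CC[C@H]1CCC(C)=C(O[Li])C1(C)C | intermediate
12 | (5R)-2,6,6-trimethyl-5-(3-methylbut-2-en-1-yl)cyclohex-1-en-1-yl trifluoromethanesulfonate | CC(C)=CC[C@H]1CCC(C)=C(OS(=O)(=O)C(F)(F)F)C1(C)C | intermediate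
13 | (3E)-4-(ring A)but-3-en-2-one | CC(C)=CC[C@H]1CCC(C)=C(/C=C/C(C)=O)C1(C)C | intermediate
14 | lithium (3E)-4-(ring A)buta-1,3-dien-2-olate | CC(C)=CC[C@H]1CCC(C)=C(/C=C/C(=C)O[Li])C1(C)C | intermediate
15 | diethyl (3E)-4-(ring A)buta-1,3-dien-2-yl phosphate | CC(C)=CC[C@H]1CCC(C)=C(/C=C/C(=C)OP(=O)(OCC)OCC)C1(C)C | intermediate
16 | lithium (3E)-4-(ring A)but-3-en-1-yn-1-ide | CC(C)=CC[C@H]1CCC(C)=C(/C=C/C#C[Li])C1(C)C | intermediate
17 | (1E)-1-(ring A)but-1-en-3-yne | CC(C)=CC[C@H]1CCC(C)=C(/C=C/C#C)C1(C)C | intermediate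
18 | dimethyl[(1E,3E)-2-methyl-4-(ring A)buta-1,3-dien-1-yl]alumane | CC(C)=CC[C@H]1CCC(C)=C(/C=C/C(C)=C/[Al](C)C)C1(C)C | intermediate
19 | (1E,3E,5E)-1-bromo-4-methyl-6-(ring A)hexa-1,3,5-triene | CC(C)=CC[C@H]1CCC(C)=C(/C=C/C(C)=C/C=C/Br)C1(C)C | intermediate
20 | (3E,5E,7E)-6-methyl-8-(ring A)octa-3,5,7-trien-1-yne | CC(C)=CC[C@H]1CCC(C)=C(/C=C/C(C)=C/C=C/C#C)C1(C)C | intermediate
21 | bromomagnesium (3S)-3-(but-3-en-1-yl)-2-methylcyclohex-1-en-1-olate | C=CCC[C@@H]1CCCC(O[Mg]Br)=C1C | intermediate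
22 | (3S)-3-(but-3-en-1-yl)-2,2-dimethylcyclohexan-1-one | C=CCC[C@@H]1CCCC(=O)C1(C)C | intermediate
23 | lithium (5R)-5-(but-3-en-1-yl)-6,6-dimethylcyclohex-1-en-1-olate | C=CCC[C@@H]1CCC=C(O[Li])C1(C)C | intermediate
24 | (3R,6RS)-3-(but-3-en-1-yl)-2,2,6-trimethylcyclohexan-1-one | C=CCC[C@@H]1CCC(C)C(=O)C1(C)C | intermediate
25 | (3S,6RS)-3-[(2E)-but-2-en-1-yl]-2,2,6-trimethylcyclohexan-1-one | C/C=C/C[C@@H]1CCC(C)C(=O)C1(C)C | intermediate
26 | lithium (5S)-5-[(2E)-but-2-en-1-yl]-2,6,6-trimethylcyclohex-1-en-1-olate | C/C=C/C[C@@H]1CCC(C)=C(O[Li])C1(C)C | intermediate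
27 | (5S)-5-[(2E)-but-2-en-1-yl]-2,6,6-trimethylcyclohex-1-en-1-yl trifluoromethanesulfonate | C/C=C/C[C@@H]1CCC(C)=C(OS(=O)(=O)C(F)(F)F)C1(C)C | intermediate
28 | (5S)-2,6,6-trimethyl-5-[(5-methyl-1,2,4-trioxolan-3-yl)methyl]cyclohex-1-en-1-yl trifluoromethanesulfonate | CC1OOC(C[C@@H]2CCC(C)=C(OS(=O)(=O)C(F)(F)F)C2(C)C)O1 | intermediate
29 | (5S)-2,6,6-trimethyl-5-(2-oxoethyl)cyclohex-1-en-1-yl trifluoromethanesulfonate | O=CC[C@@H]1CCC(C)=C(OS(=O)(=O)C(F)(F)F)C1(C)C | intermediate
30 | dimethyl 2-{2-[(1S)-2,2,4-trimethyl-3-{[(trifluoromethyl)sulfonyl]oxy}cyclohex-3-en-1-yl]ethylidene}propanedioate | COC(=O)C(=CC[C@@H]1CCC(C)=C(OS(=O)(=O)C(F)(F)F)C1(C)C)C(=O)OC | intermediate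
31 | (5S)-5-[4-hydroxy-3-(hydroxymethyl)but-2-en-1-yl]-2,6,6-trimethylcyclohex-1-en-1-yl trifluoromethanesulfonate | OCC(CO)=CC[C@@H]1CCC(C)=C(OS(=O)(=O)C(F)(F)F)C1(C)C | intermediate
32 | (5S)-5-{4-[(tert-butyldimethylsilyl)oxy]-3-{[(tert-butyldimethylsilyl)oxy]methyl}but-2-en-1-yl}-2,6,6-trimethylcyclohex-1-en-1-yl trifluoromethanesulfonate | CC(C)(C)[Si](C)(C)OCC(CO[Si](C)(C)C(C)(C)C)=CC[C@@H]1CCC(C)=C(OS(=O)(=O)C(F)(F)F)C1(C)C | intermediate
33 | (3E)-4-(ring B)but-3-en-2-one | CC(C)(C)[Si](C)(C)OCC(CO[Si](C)(C)C(C)(C)C)=CC[C@@H]1CCC(C)=C(/C=C/C(C)=O)C1(C)C | intermediate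
34 | lithium (3E)-4-(ring B)buta-1,3-dien-2-olate | CC(C)(C)[Si](C)(C)OCC(CO[Si](C)(C)C(C)(C)C)=CC[C@@H]1CCC(C)=C(/C=C/C(=C)O[Li])C1(C)C | intermediate
35 | diethyl (3E)-4-(ring B)buta-1,3-dien-2-yl phosphate | CC(C)(C)[Si](C)(C)OCC(CO[Si](C)(C)C(C)(C)C)=CC[C@@H]1CCC(C)=C(/C=C/C(=C)OP(=O)(OCC)OCC)C1(C)C | intermediate
36 | lithium (3E)-4-(ring B)but-3-en-1-yn-1-ide | CC(C)(C)[Si](C)(C)OCC(CO[Si](C)(C)C(C)(C)C)=CC[C@@H]1CCC(C)=C(/C=C/C#C[Li])C1(C)C | intermediate
37 | (1E)-1-(ring B)but-1-en-3-yne | CC(C)(C)[Si](C)(C)OCC(CO[Si](C)(C)C(C)(C)C)=CC[C@@H]1CCC(C)=C(/C=C/C#C)C1(C)C | intermediate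
38 | dimethyl[(1E,3E)-2-methyl-4-(ring B)buta-1,3-dien-1-yl]alumane | CC(C)(C)[Si](C)(C)OCC(CO[Si](C)(C)C(C)(C)C)=CC[C@@H]1CCC(C)=C(/C=C/C(C)=C/[Al](C)C)C1(C)C | intermediate
39 | (1E,3E,5E)-1-bromo-4-methyl-6-(ring B)hexa-1,3,5-triene | CC(C)(C)[Si](C)(C)OCC(CO[Si](C)(C)C(C)(C)C)=CC[C@@H]1CCC(C)=C(/C=C/C(C)=C/C=C/Br)C1(C)C | intermediate
40 | (3E,5E,7E)-6-methyl-8-(ring B)octa-3,5,7-trien-1-yne | CC(C)(C)[Si](C)(C)OCC(CO[Si](C)(C)C(C)(C)C)=CC[C@@H]1CCC(C)=C(/C=C/C(C)=C/C=C/C#C)C1(C)C | intermediate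
41 | dimethyl[(1E,3E,5E,7E)-2,6-dimethyl-8-(ring A)octa-1,3,5,7-tetraen-1-yl]alumane | CC(C)=CC[C@H]1CCC(C)=C(/C=C/C(C)=C/C=C/C(C)=C/[Al](C)C)C1(C)C | intermediate
42 | (1E,3E,5E,7E,9E)-1-bromo-4,8-dimethyl-10-(ring A)deca-1,3,5,7,9-pentaene | CC(C)=CC[C@H]1CCC(C)=C(/C=C/C(C)=C/C=C/C(C)=C/C=C/Br)C1(C)C | intermediate
43 | dimethyl[(1E,3E,5E,7E)-2,6-dimethyl-8-(ring B)octa-1,3,5,7-tetraen-1-yl]alumane | CC(C)(C)[Si](C)(C)OCC(CO[Si](C)(C)C(C)(C)C)=CC[C@@H]1CCC(C)=C(/C=C/C(C)=C/C=C/C(C)=C/[Al](C)C)C1(C)C | intermediate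
44 | (all-E,2R,2'S)-2'-{4-[(tert-butyldimethylsilyl)oxy]-3-{[(tert-butyldimethylsilyl)oxy]methyl}but-2-en-1-yl}-2-(3-methylbut-2-en-1-yl)-β,β-carotene | CC(C)=CC[C@H]1CCC(C)=C(/C=C/C(C)=C/C=C/C(C)=C/C=C/C=C(C)/C=C/C=C(C)/C=C/C2=C(C)CC[C@@H](CC=C(CO[Si](C)(C)C(C)(C)C)CO[Si](C)(C)C(C)(C)C)C2(C)C)C1(C)C | intermediate
45 | (all-E,2R,2'S)-2'-[4-hydroxy-3-(hydroxymethyl)but-2-en-1-yl]-2-(3-methylbut-2-en-1-yl)-β,β-carotene | CC(C)=CC[C@H]1CCC(C)=C(/C=C/C(C)=C/C=C/C(C)=C/C=C/C=C(C)/C=C/C=C(C)/C=C/C2=C(C)CC[C@@H](CC=C(CO)CO)C2(C)C)C1(C)C | target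

## Step count and risks

Total step count: 22. Longest linear sequence: 13 steps (steps 10–22, from 3 to 45).

**Step 21 (key step).** What may go wrong: scrambling between the two alanes (homo-assembly), slow oxidative addition or transmetalation at the bromide stage, methyl transfer from aluminium, and light- or Lewis-acid-induced E/Z isomerisation of the polyene. The fallback sets out from 20 and 40 and returns at 44. Trienyne 20 is methylaluminated as in step 21 and alane 41 is quenched with I2 (THF, −30 °C) to give the left tetraenyl iodide F1; in the same way 40 gives, through alane 43, the right tetraenyl iodide F2. Stille coupling of F1 with excess (E)-1,2-bis(tributylstannyl)ethene (Pd2(dba)3, AsPh3, NMP, 23 °C) gives the left pentaenylstannane F3. A second Stille coupling of F3 with F2 under the same catalyst forms the same C15'–C14' bond and gives 44.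

**Step 2 (and its mirror image, step 10).** What may go wrong: insufficient enantiofacial discrimination in the copper-catalysed addition to the α-substituted enone. The fallback sets out from 3 and 4 and returns at 6 and 22. Ligand-free conjugate addition (CuBr·SMe2 5 mol %, THF, −40 °C) with the same MeI/DMPU trapping gives, through the racemic bromomagnesium enolate F4, the racemic ketone F5. F5 is resolved by preparative chromatography on a chiral stationary phase; one antipode is 6 and the other is 22, so both are used.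

**Step 7 (and its twin, step 18).** What may go wrong: slow oxidative addition and insertion at the hindered tetrasubstituted triflate, so that triflate hydrolysis or polymerisation of the enone takes over. The fallback sets out from 12 and returns at 13. Sonogashira coupling of 12 with but-3-yn-2-ol (PdCl2(PPh3)2, CuI, Et3N, DMF, 50 °C) gives the propargylic alcohol F6. Trans-selective hydroalumination with NaAlH2(OCH2CH2OCH3)2 (THF, 0 °C) gives the (E)-allylic alcohol F7, and oxidation with MnO2 (CH2Cl2, 23 °C) gives 13. Step 18 would be answered in the same way, from 32 through the propargylic alcohol F8 and the (E)-allylic alcohol F9 back to 33.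

## Further compounds

F1 | step 21 | (1E,3E,5E,7E)-1-iodo-2,6-dimethyl-8-(ring A)octa-1,3,5,7-tetraene | CC(C)=CC[C@H]1CCC(C)=C(/C=C/C(C)=C/C=C/C(C)=C/I)C1(C)C
F2 | step 21 | (1E,3E,5E,7E)-1-iodo-2,6-dimethyl-8-(ring B)octa-1,3,5,7-tetraene | CC(C)(C)[Si](C)(C)OCC(CO[Si](C)(C)C(C)(C)C)=CC[C@@H]1CCC(C)=C(/C=C/C(C)=C/C=C/C(C)=C/I)C1(C)C
F3 | step 21 | tributyl[(1E,3E,5E,7E,9E)-4,8-dimethyl-10-(ring A)deca-1,3,5,7,9-pentaen-1-yl]stannane | CC(C)=CC[C@H]1CCC(C)=C(/C=C/C(C)=C/C=C/C(C)=C/C=C/[Sn](CCCC)(CCCC)CCCC)C1(C)C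
F4 | step 2 | racemic bromomagnesium 3-(but-3-en-1-yl)-2-methylcyclohex-1-en-1-olate | C=CCCC1CCCC(O[Mg]Br)=C1C
F5 | step 2 | racemic 3-(but-3-en-1-yl)-2,2-dimethylcyclohexan-1-one | C=CCCC1CCCC(=O)C1(C)C
F6 | step 7 | 4-(ring A)but-3-yn-2-ol (carbinol epimers) | CC(C)=CC[C@H]1CCC(C)=C(C#CC(C)O)C1(C)C
F7 | step 7 | (3E)-4-(ring A)but-3-en-2-ol (carbinol epimers) | CC(C)=CC[C@H]1CCC(C)=C(/C=C/C(C)O)C1(C)C
F8 | step 18 | 4-(ring B)but-3-yn-2-ol (carbinol epimers) | CC(C)(C)[Si](C)(C)OCC(CO[Si](C)(C)C(C)(C)C)=CC[C@@H]1CCC(C)=C(C#CC(C)O)C1(C)C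
F9 | step 18 | (3E)-4-(ring B)but-3-en-2-ol (carbinol epimers) | CC(C)(C)[Si](C)(C)OCC(CO[Si](C)(C)C(C)(C)C)=CC[C@@H]1CCC(C)=C(/C=C/C(C)O)C1(C)C
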